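**Strategy.** Ring A of the chromene (C4a, C5, C6, C7, C8, C8a) is a phloroglucinol. Its three oxygens differ (C5–OH, C7–OMe, C8a–O1), and the prenyl group at C8 sits between two of them. The ring is cut at C4a–C8a and C5–C6 into 3-methoxy-4-prenylcyclobutenone, which carries OMe and prenyl on neighbouring carbons, and terminal (triisopropylsilyloxy)ethyne. One heating step should assemble the ring. It should place OMe, prenyl, a single free OH (future O1) and a silyl-masked oxygen (future C5–OH) in their final positions. The free OH then anchors ring B. The C6 acyl group enters last by directed lithiation.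

Key step: step 6

Remark: the target has no stereocentre. The sp3 centres of the cyclobutenones, dienones and the hemiaminal on the way are racemic and disappear downstream. 5-Methylhex-4-enoic acid and 3-chloro-3-methylbut-1-yne are taken as purchasable.

Step 1
Reactants: 1 chloroacetaldehyde dimethyl acetal
Product: 3 methoxyacetylene (methoxyethyne), via sodium methoxyacetylide 2 (not isolated)
Conditions: NaNH2 (3.1 equiv), liq. NH3, −33 °C; NH3 evaporated; cold brine, −20 °C; low-boiling product distilled into Et2O at −78 °C
Reagents that add atoms: none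
Why: Two successive base-induced β-eliminations (loss of methanol and of HCl) followed by deprotonation of the alkyne make up the classical alkoxyacetylene synthesis from an α-chloroacetal, and the aqueous quench releases the volatile ynol ether.

Step 2
Reactants: 4 5-methylhex-4-enoic acid
Product: 5 5-methylhex-4-enoyl chloride
Conditions: (COCl)2 (1.2 equiv), DMF (cat.), CH2Cl2, 0 °C → rt; concentrated and used directly
Reagents that add atoms: oxalyl chloride, O=C(Cl)C(=O)Cl
Why: Vilsmeier-type acid chloride formation runs at or below room temperature, where the trisubstituted alkene is not attacked.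

Step 3
Reactants: 5 5-methylhex-4-enoyl chloride; 3 methoxyacetylene
Product: 7 3-methoxy-4-(3-methylbut-2-enyl)cyclobut-2-en-1-one (racemic), via prenylketene 6 (not isolated)
Conditions: 3 (2.5 equiv), Et3N (1.2 equiv, slow addition), Et2O, 0 °C → rt, dry-ice condenser; chromatography on Et3N-deactivated silica
Reagents that add atoms: none
Why: Dehydrochlorination gives the aldoketene, whose carbonyl carbon is attacked by the nucleophilic CH terminus of the ynol ether in a regiospecific thermal ketene–alkyne [2+2] cycloaddition; slow base addition and excess 3 hold down ketene dimerisation, the one-carbon tether rules out an intramolecular ketene–alkene addition, and the new C4 centre is racemic and is erased in step 6.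

Step 4
Reactants: 8 trimethylsilylacetylene
Product: 11 triisopropyl[(trimethylsilyl)ethynyloxy]silane, via lithium trimethylsilylacetylide 9 (not isolated), via lithium trimethylsilylynolate 10 (not isolated)
Conditions: n-BuLi, THF, −78 °C; LiOOt-Bu (from anhydrous t-BuOOH and LiHMDS, THF, −78 °C), −78 → 0 °C; TIPSOTf, −78 → 0 °C; hexane/aq. NaHCO3 work-up
Reagents that add atoms: tert-butyl hydroperoxide (used as its lithium salt), CC(C)(C)OO; triisopropylsilyl triflate, CC(C)[Si](OS(=O)(=O)C(F)(F)F)(C(C)C)C(C)C
Why: Oxygen transfer from lithium tert-butyl peroxide to a lithium acetylide is the established route to ynolates, and the very bulky, hard silyl triflate should silylate the ambident anion on oxygen, not on the carbon that already bears SiMe3.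

Step 5
Reactants: 11 triisopropyl[(trimethylsilyl)ethynyloxy]silane
Product: 12 (triisopropylsilyloxy)ethyne
Conditions: K2CO3 (0.1 equiv), MeOH–THF, 0 °C; pentane/water work-up, careful concentration
Reagents that add atoms: none
Why: Methoxide-catalysed protodesilylation attacks the unhindered alkynyl SiMe3 group far faster than the shielded O–Si(i-Pr)3 group, and the basic medium avoids acid-catalysed addition of methanol to the ynol ether.

Step 6
Reactants: 7 3-methoxy-4-(3-methylbut-2-enyl)cyclobut-2-en-1-one; 12 (triisopropylsilyloxy)ethyne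
Product: 17 3-methoxy-2-(3-methylbut-2-enyl)-5-(triisopropylsilyloxy)phenol, via vinylketene 13 (not isolated), via vinylcyclobutenone 14 (not isolated), via dienylketene 15 (not isolated), via cyclohexadienone 16 (not isolated)
Conditions: 12 (1.5–2 equiv), toluene (0.5 M), argon, sealed tube, 80 °C, then 110 °C until 14 is consumed
Reagents that add atoms: none
Why: Release of ring strain drives conrotatory 4π opening of 7, with the C4 prenyl chain turning outward, to vinylketene 13, whose electrophilic carbonyl carbon is attacked by the CH terminus of 12 in a [2+2] that gives 14 and creates the C8a–C4a and C6–C5 bonds. A second, reversible 4π opening gives dienylketene 15, and only the isomer with a cis central double bond can go on. Ring A is closed by disrotatory 6π electrocyclisation (C8a to C8) to dienone 16, and tautomerisation to phenol 17 makes the cascade irreversible. The closest known reaction is the Danheiser benzannulation of cyclobutenones with alkoxy- and silyloxyalkynes to resorcinol derivatives. No stereocentre is created, and the racemic centre of 7 vanishes. The one selectivity needed is the orientation of the [2+2], which the oxygen-polarised triple bond secures, so the oxygens fall 1,3,5 with prenyl between OMe and the free OH, while excess 12 and the bulky TIPS group are meant to outrun ketene dimerisation and O-to-C silyl migration.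

Step 7
Reactants: 17 3-methoxy-2-(3-methylbut-2-enyl)-5-(triisopropylsilyloxy)phenol; 18 3-chloro-3-methylbut-1-yne
Product: 19 [3-methoxy-5-(2-methylbut-3-yn-2-yloxy)-4-(3-methylbut-2-enyl)phenoxy]triisopropylsilane
Conditions: 18 (1.3 equiv), CuCl2·2H2O (1 mol %), DBU (1.5 equiv), dry MeCN, 0 °C
Reagents that add atoms: none
Why: Copper-catalysed propargylic etherification of a phenol builds the hindered tertiary ether at 0 °C, where the aryl TIPS ether and the prenyl group are inert.

Step 8
Reactants: 19 [3-methoxy-5-(2-methylbut-3-yn-2-yloxy)-4-(3-methylbut-2-enyl)phenoxy]triisopropylsilane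
Product: 23 7-methoxy-2,2-dimethyl-8-(3-methylbut-2-enyl)-5-(triisopropylsilyloxy)-2H-chromene, via allenyl dienone 20 (not isolated), via allenylphenol 21 (not isolated), via quinone methide 22 (not isolated)
Conditions: degassed xylenes, 140 °C
Reagents that add atoms: none
Why: The aromatic propargyl Claisen rearrangement can end productively only at C4a, the sole ortho CH, and enolisation, 1,5-hydrogen shift and oxa-6π electrocyclisation then close ring B, whereas attack at the blocked C8 is reversible.

Step 9
Reactants: 23 7-methoxy-2,2-dimethyl-8-(3-methylbut-2-enyl)-5-(triisopropylsilyloxy)-2H-chromene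
Product: 25 7-methoxy-5-(methoxymethoxy)-2,2-dimethyl-8-(3-methylbut-2-enyl)-2H-chromene, via tetrabutylammonium phenoxide 24 (not isolated)
Conditions: TBAF (1.05 equiv), THF, 0 °C; then MOMCl (1.5 equiv), 0 °C → rt, same flask
Reagents that add atoms: chloromethyl methyl ether, COCCl
Why: Fluoride desilylation followed by Williamson-type O-alkylation of the naked phenoxide in one flask replaces a group that shields C6 and could migrate from oxygen to a neighbouring carbanion by one that directs lithiation.

Step 10
Reactants: 26 4-hydroxyphenylacetic acid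
Product: 27 2-(4-hydroxyphenyl)-N-methoxy-N-methylacetamide
Conditions: MeNH(OMe)·HCl, EDC·HCl, N-methylmorpholine, CH2Cl2, 0 °C → rt
Reagents that add atoms: N,O-dimethylhydroxylamine hydrochloride, CNOC.Cl
Why: In this carbodiimide amide coupling the amine outcompetes the free phenol for the activated ester.

Step 11
Reactants: 27 2-(4-hydroxyphenyl)-N-methoxy-N-methylacetamide
Product: 28 N-methoxy-2-[4-(methoxymethoxy)phenyl]-N-methylacetamide
Conditions: MOMCl, i-Pr2NEt, CH2Cl2, 0 °C → rt
Reagents that add atoms: chloromethyl methyl ether, COCCl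
Why: Standard MOM protection of a phenol installs the same acid-labile group as at C5, so one final operation frees both phenols.

Step 12
Reactants: 25 7-methoxy-5-(methoxymethoxy)-2,2-dimethyl-8-(3-methylbut-2-enyl)-2H-chromene; 28 N-methoxy-2-[4-(methoxymethoxy)phenyl]-N-methylacetamide
Product: 31 1-[7-methoxy-5-(methoxymethoxy)-2,2-dimethyl-8-(3-methylbut-2-enyl)-2H-chromen-6-yl]-2-[4-(methoxymethoxy)phenyl]ethan-1-one, via aryllithium 29 (not isolated), via lithium hemiaminal 30 (not isolated)
Conditions: n-BuLi (1.1 equiv), THF, 0 °C; then 28 (1.3 equiv), −78 → 0 °C; aq. NH4Cl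
Reagents that add atoms: none
Why: Directed ortho-metalation takes place at C6, the only ring CH, flanked by the cooperating OMOM and OMe donors, and the Weinreb ketone synthesis stops at the chelated adduct 30, so the C6 acyl group is introduced without any electrophilic halogen meeting the electron-rich C3=C4 and prenyl alkenes.

Step 13
Reactants: 31 1-[7-methoxy-5-(methoxymethoxy)-2,2-dimethyl-8-(3-methylbut-2-enyl)-2H-chromen-6-yl]-2-[4-(methoxymethoxy)phenyl]ethan-1-one
Product: 32 1-[5-hydroxy-7-methoxy-2,2-dimethyl-8-(3-methylbut-2-enyl)-2H-chromen-6-yl]-2-(4-hydroxyphenyl)ethan-1-one (CNP0287261.0)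
Conditions: HCl (3 M aq., cat.), MeOH, rt → 40 °C
Reagents that add atoms: none
Why: Acid-catalysed acetal exchange removes both MOM groups (the C5 one assisted by hydrogen bonding to the ketone), and no chroman can form because neither oxygen next to the prenyl group (C7–OMe, O1) is a free phenol.

**Compound list**

1 | chloroacetaldehyde dimethyl acetal | COC(CCl)OC | starting material
2 | sodium methoxyacetylide (formed in the flask) | [Na]C#COC | intermediate
3 | methoxyacetylene | C#COC | intermediate
4 | 5-methylhex-4-enoic acid | CC(C)=CCCC(=O)O | starting material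
5 | 5-methylhex-4-enoyl chloride | CC(C)=CCCC(=O)Cl | intermediate
6 | prenylketene, 5-methylhexa-1,4-dien-1-one (formed in the flask) | CC(C)=CCC=C=O | intermediate
7 | 3-methoxy-4-(3-methylbut-2-enyl)cyclobut-2-en-1-one (racemic) | COC1=CC(=O)C1CC=C(C)C | intermediate
8 | trimethylsilylacetylene | C[Si](C)(C)C#C | starting material
9 | lithium trimethylsilylacetylide (formed in the flask) | C[Si](C)(C)C#C[Li] | intermediate
10 | lithium trimethylsilylynolate (formed in the flask) | C[Si](C)(C)C#CO[Li] | intermediate
11 | triisopropyl[(trimethylsilyl)ethynyloxy]silane | C[Si](C)(C)C#CO[Si](C(C)C)(C(C)C)C(C)C | intermediate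
12 | (triisopropylsilyloxy)ethyne | C#CO[Si](C(C)C)(C(C)C)C(C)C | intermediate
13 | vinylketene, (3Z)-3-methoxy-7-methylocta-1,3,6-trien-1-one (formed in the flask) | O=C=C/C(OC)=C/CC=C(C)C | intermediate
14 | 4-[(1Z)-1-methoxy-5-methylhexa-1,4-dienyl]-3-(triisopropylsilyloxy)cyclobut-2-en-1-one, racemic (formed in the flask) | O=C1C=C(O[Si](C(C)C)(C(C)C)C(C)C)C1/C(OC)=C/CC=C(C)C | intermediate
15 | dienylketene, (3E,5Z)-5-methoxy-9-methyl-3-(triisopropylsilyloxy)deca-1,3,5,8-tetraen-1-one, chain ends cis on the central C=C (formed in the flask) | O=C=C/C(O[Si](C(C)C)(C(C)C)C(C)C)=C\C(OC)=C\CC=C(C)C | intermediate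
16 | 5-methoxy-6-(3-methylbut-2-enyl)-3-(triisopropylsilyloxy)cyclohexa-2,4-dien-1-one, racemic (formed in the flask) | O=C1C=C(O[Si](C(C)C)(C(C)C)C(C)C)C=C(OC)C1CC=C(C)C | intermediate
17 | 3-methoxy-2-(3-methylbut-2-enyl)-5-(triisopropylsilyloxy)phenol | COc1cc(O[Si](C(C)C)(C(C)C)C(C)C)cc(O)c1CC=C(C)C | intermediate
18 | 3-chloro-3-methylbut-1-yne | C#CC(C)(C)Cl | starting material
19 | [3-methoxy-5-(2-methylbut-3-yn-2-yloxy)-4-(3-methylbut-2-enyl)phenoxy]triisopropylsilane | COc1cc(O[Si](C(C)C)(C(C)C)C(C)C)cc(OC(C)(C)C#C)c1CC=C(C)C | intermediate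
20 | 3-methoxy-2-(3-methylbut-2-enyl)-6-(3-methylbuta-1,2-dienyl)-5-(triisopropylsilyloxy)cyclohexa-2,4-dien-1-one, racemic (formed in the flask) | O=C1C(C=C=C(C)C)C(O[Si](C(C)C)(C(C)C)C(C)C)=CC(OC)=C1CC=C(C)C | intermediate
21 | 3-methoxy-2-(3-methylbut-2-enyl)-6-(3-methylbuta-1,2-dienyl)-5-(triisopropylsilyloxy)phenol (formed in the flask) | Oc1c(C=C=C(C)C)c(O[Si](C(C)C)(C(C)C)C(C)C)cc(OC)c1CC=C(C)C | intermediate
22 | ortho-quinone methide, 3-methoxy-2-(3-methylbut-2-enyl)-6-(3-methylbut-2-enylidene)-5-(triisopropylsilyloxy)cyclohexa-2,4-dien-1-one, side chain cis to C=O (formed in the flask) | O=C1/C(=C\C=C(C)C)C(O[Si](C(C)C)(C(C)C)C(C)C)=CC(OC)=C1CC=C(C)C | intermediate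
23 | 7-methoxy-2,2-dimethyl-8-(3-methylbut-2-enyl)-5-(triisopropylsilyloxy)-2H-chromene | COc1cc(O[Si](C(C)C)(C(C)C)C(C)C)c2C=CC(C)(C)Oc2c1CC=C(C)C | intermediate
24 | tetrabutylammonium 7-methoxy-2,2-dimethyl-8-(3-methylbut-2-enyl)-2H-chromen-5-olate (formed in the flask) | COc1cc([O-])c2C=CC(C)(C)Oc2c1CC=C(C)C.CCCC[N+](CCCC)(CCCC)CCCC | intermediate
25 | 7-methoxy-5-(methoxymethoxy)-2,2-dimethyl-8-(3-methylbut-2-enyl)-2H-chromene | COCOc1cc(OC)c(CC=C(C)C)c2OC(C)(C)C=Cc12 | intermediate
26 | 4-hydroxyphenylacetic acid | OC(=O)Cc1ccc(O)cc1 | starting material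
27 | 2-(4-hydroxyphenyl)-N-methoxy-N-methylacetamide | CON(C)C(=O)Cc1ccc(O)cc1 | intermediate
28 | N-methoxy-2-[4-(methoxymethoxy)phenyl]-N-methylacetamide | COCOc1ccc(CC(=O)N(C)OC)cc1 | intermediate
29 | 6-lithio derivative of 25 (formed in the flask) | [Li]c1c(OC)c(CC=C(C)C)c2OC(C)(C)C=Cc2c1OCOC | intermediate
30 | lithium hemiaminal adduct of 29 and 28, racemic (formed in the flask) | [Li]OC(Cc1ccc(OCOC)cc1)(N(C)OC)c1c(OC)c(CC=C(C)C)c2OC(C)(C)C=Cc2c1OCOC | intermediate
31 | 1-[7-methoxy-5-(methoxymethoxy)-2,2-dimethyl-8-(3-methylbut-2-enyl)-2H-chromen-6-yl]-2-[4-(methoxymethoxy)phenyl]ethan-1-one | COCOc1ccc(CC(=O)c2c(OC)c(CC=C(C)C)c3OC(C)(C)C=Cc3c2OCOC)cc1 | intermediate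
32 | 1-[5-hydroxy-7-methoxy-2,2-dimethyl-8-(3-methylbut-2-enyl)-2H-chromen-6-yl]-2-(4-hydroxyphenyl)ethan-1-one | COc1c(CC=C(C)C)c2c(c(O)c1C(=O)Cc1ccc(O)cc1)C=CC(C)(C)O2 | target

**Step count.** Total: 13 steps. The longest linear sequence is 8 steps (2, 3, 6, 7, 8, 9, 12, 13). The branches through step 1 and through steps 4 and 5 are equally long. The amide branch (10, 11) joins at step 12.

**Steps most likely to fail**

1. **Step 6.**
   - What may go wrong: the vinylogous-ester cyclobutenone may open too slowly at temperatures the terminal ynol ether tolerates. O-to-C silyl migration or oligomerisation of the alkyne, ketene dimerisation, or a 1,5-hydrogen shift in the inward-rotated vinylketene could then overtake the [2+2] capture.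
   - Fallback: exchange the roles of the two components. It sets out from 3 and 12 and comes back at 17.
   - Cycloaddition of 12 with ketene gas (a known reaction of silyloxyacetylenes) should give 3-(triisopropylsilyloxy)cyclobut-2-en-1-one F1.
   - Deprotonation of 3 with n-BuLi and alkylation with prenyl bromide in THF/DMPU should give 1-methoxy-5-methylhex-4-en-1-yne F2.
   - Heating F1 with F2 in toluene runs the same type of cascade but forms C8–C8a and C6–C7 instead. The cyclobutenone now has no C4 substituent that could shift a hydrogen, and the partner is an internal alkoxyalkyne, the best-documented class. The polarity of F2 places prenyl next to the new OH, so the product is again 17.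

2. **Step 5.**
   - What may go wrong: loss of the O-silyl group or addition of methanol across the ynol ether may compete with C–Si cleavage, and the fairly volatile product may be lost on isolation.
   - Fallback: postpone the C–Si cleavage until the ring is built. It sets out from 11 (together with 7) and comes back at 17.
   - Heating 7 with 11 under the conditions of step 6 should give 3-methoxy-2-(3-methylbut-2-enyl)-5-(triisopropylsilyloxy)-6-(trimethylsilyl)phenol F3. The silicon on the nucleophilic alkyne carbon reinforces the polarity of the [2+2].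
   - Brief treatment with CF3CO2H in CH2Cl2 at −20 °C (ipso-protodesilylation of a very electron-rich arylsilane) should then deliver 17.

3. **Step 12.**
   - What may go wrong: a proton may transfer from the acidic benzylic CH2 of the amide to the hindered aryllithium, or metalation may drift to the benzylic–allylic CH2 at C8.
   - Fallback: reverse the polarity and avoid strong base on the chromene. It sets out from 23 and comes back at 31.
   - TBAF with aqueous work-up gives 7-methoxy-2,2-dimethyl-8-(3-methylbut-2-enyl)-2H-chromen-5-ol F4.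
   - Casnati–Skattebøl ortho-formylation (MgCl2, Et3N, paraformaldehyde, MeCN, reflux) can only reach C6 and gives 5-hydroxy-7-methoxy-2,2-dimethyl-8-(3-methylbut-2-enyl)-2H-chromene-6-carbaldehyde F5.
   - MOMCl/i-Pr2NEt gives 7-methoxy-5-(methoxymethoxy)-2,2-dimethyl-8-(3-methylbut-2-enyl)-2H-chromene-6-carbaldehyde F6.
   - Addition of 4-(methoxymethoxy)benzylmagnesium chloride F7 (from the known benzyl chloride and magnesium, Et2O, 0 °C) gives 1-[7-methoxy-5-(methoxymethoxy)-2,2-dimethyl-8-(3-methylbut-2-enyl)-2H-chromen-6-yl]-2-[4-(methoxymethoxy)phenyl]ethan-1-ol F8 (racemic).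
   - Dess–Martin oxidation buffered with NaHCO3 then gives 31.

**Further compounds**

F1 | step 6 | 3-(triisopropylsilyloxy)cyclobut-2-en-1-one | O=C1C=C(O[Si](C(C)C)(C(C)C)C(C)C)C1
F2 | step 6 | 1-methoxy-5-methylhex-4-en-1-yne | COC#CCC=C(C)C
F3 | step 5 | 3-methoxy-2-(3-methylbut-2-enyl)-5-(triisopropylsilyloxy)-6-(trimethylsilyl)phenol | COc1cc(O[Si](C(C)C)(C(C)C)C(C)C)c([Si](C)(C)C)c(O)c1CC=C(C)C
F4 | step 12 | 7-methoxy-2,2-dimethyl-8-(3-methylbut-2-enyl)-2H-chromen-5-ol | COc1cc(O)c2C=CC(C)(C)Oc2c1CC=C(C)C
F5 | step 12 | 5-hydroxy-7-methoxy-2,2-dimethyl-8-(3-methylbut-2-enyl)-2H-chromene-6-carbaldehyde | COc1c(C=O)c(O)c2C=CC(C)(C)Oc2c1CC=C(C)C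
F6 | step 12 | 7-methoxy-5-(methoxymethoxy)-2,2-dimethyl-8-(3-methylbut-2-enyl)-2H-chromene-6-carbaldehyde | COCOc1c(C=O)c(OC)c(CC=C(C)C)c2OC(C)(C)C=Cc12
F7 | step 12 | 4-(methoxymethoxy)benzylmagnesium chloride | COCOc1ccc(C[Mg]Cl)cc1
F8 | step 12 | 1-[7-methoxy-5-(methoxymethoxy)-2,2-dimethyl-8-(3-methylbut-2-enyl)-2H-chromen-6-yl]-2-[4-(methoxymethoxy)phenyl]ethan-1-ol (racemic) | COCOc1ccc(CC(O)c2c(OC)c(CC=C(C)C)c3OC(C)(C)C=Cc3c2OCOC)cc1
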